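**Plan**

- The target is 4-hydroxy-2-methoxy-6-pentadecylphenyl acetate (ring numbered C1 OAc, C2 OMe, C4 OH, C6 C15H31). It is achiral, so no stereocentre has to be set.
- Retrosynthesis first cuts the acetyl C–O bond at C1 and the O–Si bond of a silyl ether at C4. It then cuts the C1–O bond and the C6–chain bond together, leading back to a C1≡C6 aryne and pentadecylmagnesium bromide.
- Enabling feature: the chain-bearing C6 and the oxygenated C1 are adjacent ring carbons, and C1 has the methoxy-bearing C2 as its other neighbour. The C1/C6 pair maps onto the two carbons of an aryne, and the C2–O bond decides which end takes the carbon nucleophile.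
- Forward order: silylation of 3-fluoro-5-methoxyphenol; Grignard formation from 1-bromopentadecane; one-pot lithiation, fluoride loss, chain attachment at C6 and borate–peroxide oxygenation at C1; acetylation; desilylation.
- No ring is formed; the benzene ring is bought with the fluorophenol.

Key step: step 3

**Route**

Step 1
Reactants: 1 3-fluoro-5-methoxyphenol
Product: 2 1-fluoro-3-methoxy-5-(triisopropylsilyloxy)benzene
Conditions: TIPSCl (1.2 equiv), imidazole (2.5 equiv), DMF, 0 °C to rt
Reagents that add atoms: triisopropylsilyl chloride, CC(C)[Si](Cl)(C(C)C)C(C)C
Why: Imidazole-promoted silylation of a phenol (silyl ether formation) is general, and the bulky triisopropylsilyl ether is chosen because it should withstand sec-butyllithium and neither direct nor allow metalation at its ortho positions.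

Step 2
Reactants: 3 1-bromopentadecane
Product: 4 pentadecylmagnesium bromide
Conditions: Mg turnings (1.3 equiv), I2 (one crystal), THF, 45 °C, slow addition of 3; titrated and used as THF solution
Reagents that add atoms: magnesium, [Mg]
Why: Grignard formation by insertion of magnesium into a primary C–Br bond is routine, and slow addition of the bromide to an excess of activated metal should keep Wurtz homocoupling low.

Step 3
Reactants: 2 1-fluoro-3-methoxy-5-(triisopropylsilyloxy)benzene, 4 pentadecylmagnesium bromide
Product: 9 2-methoxy-6-pentadecyl-4-(triisopropylsilyloxy)phenol, via 2-fluoro-6-methoxyaryllithium 5 (not isolated), via 3-methoxyaryne 6 (not isolated), via arylmagnesium bromide 7 (not isolated), via dimethyl arylboronate 8 (not isolated)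
Conditions: sec-BuLi (1.1 equiv), THF, −78 °C, 1 h; 4 (3 equiv, THF), −78 °C to 50 °C; B(OMe)3 (5 equiv), −78 °C to rt; 30% aq. H2O2, 0 °C to rt
Reagents that add atoms: sec-butyllithium, CCC(C)[Li] (lithium of 5); trimethyl borate, COB(OC)OC (boron and methoxy groups of 8); hydrogen peroxide, OO (phenol oxygen of 9)
Why: sec-Butyllithium should remove the ring proton between fluorine and methoxy, the only one acidified by two flanking heteroatoms (the triisopropylsilyl ether shields its own neighbours), and on warming aryllithium 5 expels LiF to give aryne 6 with the formal triple bond between C1 and C6 (target numbering). Grignard reagent 4, present in excess, adds its carbon to C6 and leaves magnesium on C1 (7); trimethyl borate turns this C–Mg bond into a C–B bond (8), and hydroperoxide then induces the 1,2-shift of the aryl group from boron to oxygen, hydrolysis of the borate ester giving phenol 9. The closest known reaction types are the deprotonative generation of 3-methoxyarynes from 3-haloanisoles, aryne carbomagnesiation with electrophilic capture of the ortho-metalated adduct, and the borate–peroxide hydroxylation of aryl Grignard reagents. No ring is closed and no stereocentre is created. The selectivity needed is regiochemical: the nucleophile must bond to C6 and not to C1, and this is secured by the C2 methoxy group, whose inductive withdrawal distorts the aryne and stabilises the negative charge developing on the adjacent C1, whereas the C4 silyloxy group, meta to C6, exerts only a weak bias. The threefold excess of 4 is meant to outrun addition of 5 or 7 to the aryne; the surplus reagent is destroyed in the oxidation and its residue removed by chromatography.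

Step 4
Reactants: 9 2-methoxy-6-pentadecyl-4-(triisopropylsilyloxy)phenol
Product: 10 2-methoxy-6-pentadecyl-4-(triisopropylsilyloxy)phenyl acetate
Conditions: Ac2O (1.5 equiv), DMAP (0.1 equiv), pyridine, rt
Reagents that add atoms: acetic anhydride, CC(=O)OC(C)=O
Why: DMAP-catalysed acylation (nucleophilic catalysis through the N-acetylpyridinium ion) should acetylate even a phenol flanked by an alkyl chain and a methoxy group, and the aryl silyl ether is inert to these conditions.

Step 5
Reactants: 10 2-methoxy-6-pentadecyl-4-(triisopropylsilyloxy)phenyl acetate
Product: 11 4-hydroxy-2-methoxy-6-pentadecylphenyl acetate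
Conditions: TBAF (1.2 equiv), AcOH (1.5 equiv), THF, 0 °C
Reagents that add atoms: none
Why: Fluoride-induced desilylation, driven by the strength of the Si–F bond, should free the C4 phenol, while acetic acid protonates the phenoxide as it forms so that the medium does not become basic enough to hydrolyse or transfer the C1 acetate.

**Compound list**

1 | 3-fluoro-5-methoxyphenol | COc1cc(O)cc(F)c1 | starting material
2 | 1-fluoro-3-methoxy-5-(triisopropylsilyloxy)benzene | COc1cc(F)cc(O[Si](C(C)C)(C(C)C)C(C)C)c1 | intermediate
3 | 1-bromopentadecane | CCCCCCCCCCCCCCCBr | starting material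
4 | pentadecylmagnesium bromide | CCCCCCCCCCCCCCC[Mg]Br | intermediate
5 | [2-fluoro-6-methoxy-4-(triisopropylsilyloxy)phenyl]lithium | [Li]c1c(F)cc(O[Si](C(C)C)(C(C)C)C(C)C)cc1OC | intermediate
6 | 3-methoxy-5-(triisopropylsilyloxy)benzyne (1,2-didehydrobenzene) | COC1=CC(O[Si](C(C)C)(C(C)C)C(C)C)=CC#C1 | intermediate
7 | [2-methoxy-6-pentadecyl-4-(triisopropylsilyloxy)phenyl]magnesium bromide | CCCCCCCCCCCCCCCc1cc(O[Si](C(C)C)(C(C)C)C(C)C)cc(OC)c1[Mg]Br | intermediate
8 | dimethyl [2-methoxy-6-pentadecyl-4-(triisopropylsilyloxy)phenyl]boronate | CCCCCCCCCCCCCCCc1cc(O[Si](C(C)C)(C(C)C)C(C)C)cc(OC)c1B(OC)OC | intermediate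
9 | 2-methoxy-6-pentadecyl-4-(triisopropylsilyloxy)phenol | CCCCCCCCCCCCCCCc1cc(O[Si](C(C)C)(C(C)C)C(C)C)cc(OC)c1O | intermediate
10 | 2-methoxy-6-pentadecyl-4-(triisopropylsilyloxy)phenyl acetate | CCCCCCCCCCCCCCCc1cc(O[Si](C(C)C)(C(C)C)C(C)C)cc(OC)c1OC(C)=O | intermediate
11 | 4-hydroxy-2-methoxy-6-pentadecylphenyl acetate | CCCCCCCCCCCCCCCc1cc(O)cc(OC)c1OC(C)=O | target

**Step count**

Total steps: 5. Longest linear sequence: 4 steps (steps 1, 3, 4 and 5 from compound 1; step 2 is a one-step side branch from compound 3).

**Steps most likely to fail**

1. Step 3. Several processes could erode the one-pot sequence: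
- the aryne may be intercepted by aryllithium 5 or arylmagnesium 7 instead of by 4, giving oligomers;
- the Grignard reagent may transfer a β-hydride instead of its carbon, reducing the aryne;
- some deprotonation may occur between fluorine and the silyl ether, leading to the regioisomeric aryne;
- the crowded arylmagnesium may be protonated before it is borylated.

The fallback gives up the aryne and makes the two bonds by classical oxidation and cross-coupling. It sets out from Grignard reagent 4 and rejoins the route at 9. Purchased 5-bromovanillin F1 (3-bromo-4-hydroxy-5-methoxybenzaldehyde) would undergo Dakin oxidation (H2O2, aq. NaOH, under argon). This passes through 3-bromo-4-hydroxy-5-methoxyphenyl formate F2, which is hydrolysed in the flask to 2-bromo-6-methoxybenzene-1,4-diol F3. The unhindered C4 hydroxyl, flanked by two hydrogens, would be silylated in preference to the C1 hydroxyl between bromine and methoxy (TIPSCl, imidazole, DMF, 0 °C), giving 2-bromo-6-methoxy-4-(triisopropylsilyloxy)phenol F4. Kumada coupling of F4 with 4 (3 equiv, the first serving to deprotonate the phenol; PdCl2(dppf) 5 mol %, THF, 50 °C) should then give 9.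

2. Step 5. Once fluoride unveils the C4 phenoxide, the C1 acetyl group may be lost or passed from one molecule to another, giving mixtures of regioisomeric monoacetates and diol.

The fallback relies on steric differentiation of two acetates instead of a silyl group. It sets out from 9 and rejoins the route at 11. Compound 9 would be desilylated (TBAF, degassed THF, 0 °C) to 2-methoxy-6-pentadecylbenzene-1,4-diol F5. This is acetylated in the same flask (Ac2O, pyridine, DMAP) to 2-methoxy-6-pentadecyl-1,4-phenylene diacetate F6. Aminolysis with pyrrolidine (1.05 equiv, CH2Cl2, 0 °C) should then remove the exposed C4 acetate and leave the C1 acetate, shielded by the chain and the methoxy group, to give 11.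

3. Step 2. Wurtz homocoupling of the long-chain bromide at the metal surface and sluggish initiation could give a weak, contaminated reagent that starves the aryne step of nucleophile.

The fallback makes the same reagent by halogen–lithium exchange and transmetalation. It sets out from 3 and rejoins the route at 4. Finkelstein exchange (NaI, acetone, reflux) would give 1-iodopentadecane F7. Iodine–lithium exchange with tert-butyllithium (2.1 equiv, pentane–Et2O, −78 °C) would give pentadecyllithium F8, and transmetalation with MgBr2·OEt2 (THF, −78 °C to 0 °C) would deliver 4.

**Further compounds**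

F1 | step 3 | 5-bromovanillin (3-bromo-4-hydroxy-5-methoxybenzaldehyde), purchased | COc1cc(C=O)cc(Br)c1O
F2 | step 3 | 3-bromo-4-hydroxy-5-methoxyphenyl formate | COc1cc(OC=O)cc(Br)c1O
F3 | step 3 | 2-bromo-6-methoxybenzene-1,4-diol | COc1cc(O)cc(Br)c1O
F4 | step 3 | 2-bromo-6-methoxy-4-(triisopropylsilyloxy)phenol | COc1cc(O[Si](C(C)C)(C(C)C)C(C)C)cc(Br)c1O
F5 | step 5 | 2-methoxy-6-pentadecylbenzene-1,4-diol | CCCCCCCCCCCCCCCc1cc(O)cc(OC)c1O
F6 | step 5 | 2-methoxy-6-pentadecyl-1,4-phenylene diacetate | CCCCCCCCCCCCCCCc1cc(OC(C)=O)cc(OC)c1OC(C)=O
F7 | step 2 | 1-iodopentadecane | CCCCCCCCCCCCCCCI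
F8 | step 2 | pentadecyllithium | [Li]CCCCCCCCCCCCCCC
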